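## Retrosynthetic overview
- Target 17 comes from the fully masked (S)-ether 16 by one mild acidolysis, which removes three MOM acetals and one bis(4-methoxyphenyl)methyl (BMPM) ether. Cutting the Cα–CH2(ring B) bond of 16 gives the achiral glycolyl ketone 11 and the benzylic bromide 14, which are joined by a catalytic enantioselective phase-transfer benzylation.
- Enabling feature: the O–Cα–C(=O) unit on C1' of ring A. Cα sits between the aryl ketone carbonyl and an ether oxygen, next to the ortho C2'–O group, so it gives one flat (Z)-enediol-type enolate that a chiral cation can shield on one face. The benzylic carbon of ring B is activated for SN2 by the para C4–O.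
- Ketone 11 comes from aryl bromide 5 and Weinreb amide 8. Bromide 5 comes from the symmetric dibromide 3 and thus from 2-methylresorcinol 1; two successive Br/Li exchanges place the prenyl group on C5' and the glycolyl group on C1'.
- Bromide 14 comes from 4-hydroxybenzyl alcohol 12 by MOM protection and an Appel reaction.
- No ring is formed in the route: rings A and B are bought as 1 and 12.

Key step: step 8

Remark on the chemistry: the stereodescriptor of the target corresponds to (S) at Cα (O > C=O > CH2 > H). The ammonium salt of step 8 is a known catalyst, made from hydrocinchonidine by quaternisation and O-allylation, and is not counted as a step.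

## Route

Step 1
Reactants: 1 2-methylresorcinol
Product: 2 4,6-dibromo-2-methylbenzene-1,3-diol
Conditions: NBS (2.05 equiv), MeCN, 0 °C to rt
Reagents that add atoms: N-bromosuccinimide, O=C1CCC(=O)N1Br
Why: Electrophilic aromatic bromination, in which C4 and C6 are the only free positions ortho/para to the two hydroxyls (C2 is blocked by methyl, C5 is meta to both), so the symmetric dibromide should form.

Step 2
Reactants: 2 4,6-dibromo-2-methylbenzene-1,3-diol
Product: 3 1,5-dibromo-2,4-bis(methoxymethoxy)-3-methylbenzene
Conditions: NaH (2.4 equiv), MOMCl (2.4 equiv), DMF, 0 °C to rt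
Reagents that add atoms: chloromethyl methyl ether, COCCl
Why: Williamson-type O-alkylation of both flanked phenoxides with the small, very reactive MOMCl gives acetals that tolerate organolithiums and hydroxide and that chelate lithium in the next steps.

Step 3
Reactants: 3 1,5-dibromo-2,4-bis(methoxymethoxy)-3-methylbenzene
Product: 5 1-bromo-2,4-bis(methoxymethoxy)-3-methyl-5-(3-methylbut-2-en-1-yl)benzene, via aryllithium 4 (not isolated)
Conditions: n-BuLi (1.0 equiv), THF, −78 °C; then prenyl bromide (1.3 equiv), −78 °C to 0 °C
Reagents that add atoms: prenyl bromide (1-bromo-3-methylbut-2-ene), CC(C)=CCBr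
Why: Bromine–lithium exchange followed by SN2 allylation, in which either bromine of the symmetric 3 gives the same OMOM-chelated aryllithium, a second exchange on the already anionic ring is disfavoured, and the primary end of prenyl bromide is the accessible one.

Step 4
Reactants: 6 bis(4-methoxyphenyl)methanol; 7 2-chloro-N-methoxy-N-methylacetamide
Product: 8 2-[bis(4-methoxyphenyl)methoxy]-N-methoxy-N-methylacetamide
Conditions: NaH (1.1 equiv), THF, 0 °C; then 7, Bu4NI (5 mol %), 0 °C to rt
Reagents that add atoms: none
Why: Williamson ether synthesis, in which the sodium alkoxide of 6 displaces the carbonyl-activated primary chloride faster than it attacks the N-methoxyamide carbonyl.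

Step 5
Reactants: 5 1-bromo-2,4-bis(methoxymethoxy)-3-methyl-5-(3-methylbut-2-en-1-yl)benzene; 8 2-[bis(4-methoxyphenyl)methoxy]-N-methoxy-N-methylacetamide
Product: 11 2-[bis(4-methoxyphenyl)methoxy]-1-[2,4-bis(methoxymethoxy)-3-methyl-5-(3-methylbut-2-en-1-yl)phenyl]ethan-1-one, via aryllithium 9 (not isolated), via tetrahedral lithium adduct 10 (not isolated)
Conditions: n-BuLi (1.05 equiv), THF, −78 °C; then 8, −78 °C to 0 °C; then H2O
Reagents that add atoms: none
Why: Bromine–lithium exchange and Weinreb ketone synthesis, in which the exchange at −78 °C outruns deprotonation of the allylic/benzylic CH2 and the N,O-chelated adduct 10 blocks over-addition until the neutral aqueous quench, which also spares the acid-labile BMPM ether.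

Step 6
Reactants: 12 4-hydroxybenzyl alcohol
Product: 13 [4-(methoxymethoxy)phenyl]methanol
Conditions: K2CO3 (1.5 equiv), MOMCl (1.05 equiv), acetone, 0 °C to rt
Reagents that add atoms: chloromethyl methyl ether, COCCl
Why: Phenol-selective Williamson-type O-alkylation, because K2CO3 ionises only the phenol and the phenoxide outcompetes the neutral benzylic alcohol for the limiting MOMCl.

Step 7
Reactants: 13 [4-(methoxymethoxy)phenyl]methanol
Product: 14 1-(bromomethyl)-4-(methoxymethoxy)benzene
Conditions: CBr4 (1.2 equiv), PPh3 (1.2 equiv), CH2Cl2, 0 °C; short filtration, used at once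
Reagents that add atoms: carbon tetrabromide, BrC(Br)(Br)Br
Why: Appel reaction, whose neutral conditions convert the primary benzylic alcohol through its alkoxyphosphonium salt into the bromide without releasing acid that would cleave the MOM acetal.

Step 8
Reactants: 11 2-[bis(4-methoxyphenyl)methoxy]-1-[2,4-bis(methoxymethoxy)-3-methyl-5-(3-methylbut-2-en-1-yl)phenyl]ethan-1-one; 14 1-(bromomethyl)-4-(methoxymethoxy)benzene
Product: 16 (2S)-2-[bis(4-methoxyphenyl)methoxy]-1-[2,4-bis(methoxymethoxy)-3-methyl-5-(3-methylbut-2-en-1-yl)phenyl]-3-[4-(methoxymethoxy)phenyl]propan-1-one, via (Z)-enolate 15 (not isolated)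
Conditions: O(9)-allyl-N-(2,3,4-trifluorobenzyl)hydrocinchonidinium bromide (10 mol %), CsOH·H2O (4 equiv), 14 (1.5 equiv), CH2Cl2/hexane 1:1, −35 °C
Reagents that add atoms: none
Why: Solid CsOH removes a Cα proton of 11 at the interface, the chiral quaternary ammonium cation carries the (Z)-enolate 15 into the organic phase as a tight contact ion pair, and this ion pair displaces bromide from 14 in an SN2 C-alkylation (asymmetric phase-transfer-catalysed glycolate alkylation). The closest known reaction type is the cinchonidinium-catalysed benzylation of α-(diarylmethoxy)acetophenones bearing an ortho-alkoxy group with para-oxygenated benzyl bromides, where the aryl ketone usually serves only as an ester surrogate but here is ring A of the target itself. No ring is closed in this step. The one new stereocentre, Cα, is controlled by the catalyst: the cation covers one enolate face while the bulky diarylmethyl ether and the twisted ring A rest against its quinoline and benzyl walls, so the bromide reaches only the open face, and cinchonidine-derived salts give the (S)-ether in this reaction class whereas the cinchonine-derived pseudoenantiomer would give (R). The step needs C- over O-alkylation, mono- over dialkylation and a configurationally stable product, which are secured by the soft benzylic bromide, by the shielding of the remaining tertiary Cα–H of 16 between the diarylmethoxy and benzyl groups at −35 °C, and by base-stable MOM masking of all phenols beside a base-inert prenyl alkene. In one operation the C14 and C7 halves are united, all 21 skeletal carbons and all five oxygens are in place at their final oxidation level, and the only stereocentre is set from an achiral precursor.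

Step 9
Reactants: 16 (2S)-2-[bis(4-methoxyphenyl)methoxy]-1-[2,4-bis(methoxymethoxy)-3-methyl-5-(3-methylbut-2-en-1-yl)phenyl]-3-[4-(methoxymethoxy)phenyl]propan-1-one
Product: 17 lespeflorin C5, (2S)-1-[2,4-dihydroxy-3-methyl-5-(3-methylbut-2-en-1-yl)phenyl]-2-hydroxy-3-(4-hydroxyphenyl)propan-1-one
Conditions: HCl (1.25 M in MeOH), MeOH, 0 °C to 35 °C
Reagents that add atoms: none
Why: Acid-catalysed transacetalisation and SN1 solvolysis, in which the three MOM acetals and the doubly p-methoxy-stabilised benzhydryl ether all ionise in dilute methanolic HCl and methanol traps the cations, while the Cα–O bond is never broken so the (S) configuration is kept and the dilute acid should leave the prenyl alkene unprotonated.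

## Compound list
1 | 2-methylresorcinol | Cc1c(O)cccc1O | starting material
2 | 4,6-dibromo-2-methylbenzene-1,3-diol | Cc1c(O)c(Br)cc(Br)c1O | intermediate
3 | 1,5-dibromo-2,4-bis(methoxymethoxy)-3-methylbenzene | Cc1c(OCOC)c(Br)cc(Br)c1OCOC | intermediate
4 | [5-bromo-2,4-bis(methoxymethoxy)-3-methylphenyl]lithium (formed in the flask) | Cc1c(OCOC)c([Li])cc(Br)c1OCOC | intermediate
5 | 1-bromo-2,4-bis(methoxymethoxy)-3-methyl-5-(3-methylbut-2-en-1-yl)benzene | CC(C)=CCc1cc(Br)c(OCOC)c(C)c1OCOC | intermediate
6 | bis(4-methoxyphenyl)methanol | COc1ccc(cc1)C(O)c1ccc(OC)cc1 | starting material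
7 | 2-chloro-N-methoxy-N-methylacetamide | CON(C)C(=O)CCl | starting material
8 | 2-[bis(4-methoxyphenyl)methoxy]-N-methoxy-N-methylacetamide | CON(C)C(=O)COC(c1ccc(OC)cc1)c1ccc(OC)cc1 | intermediate
9 | [2,4-bis(methoxymethoxy)-3-methyl-5-(3-methylbut-2-en-1-yl)phenyl]lithium (formed in the flask) | CC(C)=CCc1cc([Li])c(OCOC)c(C)c1OCOC | intermediate
10 | tetrahedral lithium alkoxide from 9 and 8, racemic at the hemiaminal carbon (formed in the flask) | CC(C)=CCc1cc(C(O[Li])(COC(c2ccc(OC)cc2)c2ccc(OC)cc2)N(C)OC)c(OCOC)c(C)c1OCOC | intermediate
11 | 2-[bis(4-methoxyphenyl)methoxy]-1-[2,4-bis(methoxymethoxy)-3-methyl-5-(3-methylbut-2-en-1-yl)phenyl]ethan-1-one | CC(C)=CCc1cc(C(=O)COC(c2ccc(OC)cc2)c2ccc(OC)cc2)c(OCOC)c(C)c1OCOC | intermediate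
12 | 4-hydroxybenzyl alcohol | OCc1ccc(O)cc1 | starting material
13 | [4-(methoxymethoxy)phenyl]methanol | COCOc1ccc(CO)cc1 | intermediate
14 | 1-(bromomethyl)-4-(methoxymethoxy)benzene | COCOc1ccc(CBr)cc1 | intermediate
15 | (Z)-enolate of 11, drawn as the caesium salt, ion-paired with the catalyst cation in the organic phase (formed in the flask) | [Cs+].[O-]/C(=C\OC(c1ccc(OC)cc1)c1ccc(OC)cc1)c1cc(CC=C(C)C)c(OCOC)c(C)c1OCOC | intermediate
16 | (2S)-2-[bis(4-methoxyphenyl)methoxy]-1-[2,4-bis(methoxymethoxy)-3-methyl-5-(3-methylbut-2-en-1-yl)phenyl]-3-[4-(methoxymethoxy)phenyl]propan-1-one | CC(C)=CCc1cc(C(=O)[C@@H](OC(c2ccc(OC)cc2)c2ccc(OC)cc2)Cc2ccc(OCOC)cc2)c(OCOC)c(C)c1OCOC | intermediate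
17 | lespeflorin C5, (2S)-1-[2,4-dihydroxy-3-methyl-5-(3-methylbut-2-en-1-yl)phenyl]-2-hydroxy-3-(4-hydroxyphenyl)propan-1-one | CC(C)=CCc1cc(C(=O)[C@@H](O)Cc2ccc(O)cc2)c(O)c(C)c1O | target

## Step count and risks
Total step count: 9. Longest linear sequence: 6 (steps 1, 2, 3, 5, 8, 9).

Steps most likely to fail:

**Step 8.** Facial discrimination inside the ion pair may be poor, because ring A is more crowded than the simple aryl ketones of this reaction class. The labile bromide may also be hydrolysed by hydroxide before it is alkylated.

The fallback separates bond formation from stereocontrol. It sets out from 11 and 14 and comes back at 16.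
- Ketone 11 is deprotonated with LiHMDS in THF at −78 °C and alkylated with 14 without any chiral controller, giving the racemic protected ether F1.
- The enantiomers are separated by preparative SFC on a polysaccharide chiral phase; the (S)-enantiomer is 16.
- The (R)-configured protected ether F2 is returned to F1 by DBU-mediated enolisation in toluene and resolved again.

**Step 9.** The prenyl alkene may be protonated and cyclise onto the liberated C4' hydroxyl. Slow acid-catalysed enolisation of the α-hydroxy ketone may erode the configuration during the time the MOM groups need.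

The fallback is a staged unmasking that avoids Brønsted acid once the phenols are free. It sets out from 16 and comes back at 17.
- Camphorsulfonic acid (5 mol %) in MeOH/CH2Cl2 at 0 °C should solvolyse only the BMPM ether, giving the tris-MOM (S)-hydroxy ketone F3.
- TMSOTf and 2,2'-bipyridyl in MeCN at 0 °C to rt should convert the aromatic MOM ethers, under weakly basic conditions, into the per-silylated (S)-ether F4.
- Ether F4 is hydrolysed to 17 on addition of water.

**Step 3.** Possible problems are incomplete or double exchange, attack at the tertiary end of the allylic bromide, and coupling of the aryllithium with the butyl bromide formed in the exchange.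

The fallback replaces the organolithium substitution with a cross-coupling. It sets out from 3 and comes back at 5. A Stille coupling of 3 with a deficit of tributyl(3-methylbut-2-en-1-yl)stannane under Pd(PPh3)4 in DMF at 90 °C should give 5. Unreacted 3 is recovered and resubmitted.

## Further compounds
F1 | step 8 | racemic 2-[bis(4-methoxyphenyl)methoxy]-1-[2,4-bis(methoxymethoxy)-3-methyl-5-(3-methylbut-2-en-1-yl)phenyl]-3-[4-(methoxymethoxy)phenyl]propan-1-one | CC(C)=CCc1cc(C(=O)C(OC(c2ccc(OC)cc2)c2ccc(OC)cc2)Cc2ccc(OCOC)cc2)c(OCOC)c(C)c1OCOC
F2 | step 8 | (2R)-enantiomer of 16 | CC(C)=CCc1cc(C(=O)[C@H](OC(c2ccc(OC)cc2)c2ccc(OC)cc2)Cc2ccc(OCOC)cc2)c(OCOC)c(C)c1OCOC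
F3 | step 9 | (2S)-1-[2,4-bis(methoxymethoxy)-3-methyl-5-(3-methylbut-2-en-1-yl)phenyl]-2-hydroxy-3-[4-(methoxymethoxy)phenyl]propan-1-one | CC(C)=CCc1cc(C(=O)[C@@H](O)Cc2ccc(OCOC)cc2)c(OCOC)c(C)c1OCOC
F4 | step 9 | (2S)-tetrakis(trimethylsilyl) ether of 17 | CC(C)=CCc1cc(C(=O)[C@@H](O[Si](C)(C)C)Cc2ccc(O[Si](C)(C)C)cc2)c(O[Si](C)(C)C)c(C)c1O[Si](C)(C)C
F0 | step 3 | none | none
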